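Readings and results come from a simulation from invented constants; the scatter is artificial.

Complex with one exchanged is a way station: on the card its exit to over-reaction product runs one way, so the end state holds it as loss, and what matters is how fast it leaks. Starting complex is the limiting reagent, 20 mM against 30.0 mM of incoming ligand, so I keep the ledger in it.

all flasks: starting complex 20 mM
- dawn: incoming ligand 30 mM; leaving ligand 40 mM; the very flask that is asked about, followed so far
- winter: incoming ligand 60 mM; leaving ligand 40 mM; run made earlier
- flask: incoming ligand 30.0 mM; leaving ligand 40.0 mM; time 6.0 min

| run | time / min | complex with one exchanged / % | starting complex / % |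
|---|---|---|---|
| dawn | 0.333 | 13.0 | 84.5 |
| dawn | 1.00 | 28.7 | 67.0 |
| dawn | 1.50 | 33.6 | 59.1 |
| dawn | 2.50 | 35.3 | 52.3 |
| dawn | 4.00 | 34.2 | 46.6 |
| dawn | 5.00 | 34.5 | 41.2 |
| dawn | 6.00 | 30.2 | 42.4 |
| winter | 0.167 | 14.1 | 84.5 |
| winter | 0.333 | 23.8 | 72.2 |
| winter | 0.667 | 34.1 | 55.2 |
| winter | 1.00 | 43.0 | 45.6 |
| winter | 1.33 | 45.8 | 38.7 |
| winter | 2.00 | 49.7 | 29.5 |
| winter | 2.50 | 49.3 | 26.9 |

(standard deviation of a reading: 1 percentage point)
- complex with one exchanged, in percent of the starting complex first charged, at 6.0 min
- what to do for the largest gain in complex with one exchanged; "none" if nothing gains more than 2 percentage points (alpha / gamma / beta / eta / none)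
- complex with one exchanged present, with what was taken out counted in, in percent of the starting complex first charged, after beta
- complex with one exchanged present, with what was taken out counted in, in percent of the starting complex first charged, after eta
- alpha: at 6.0 min add incoming ligand, 100% of the amount charged, then wait 3.0 min
- gamma: change nothing and wait 3.0 min more
- beta: at 6.0 min add starting complex, 50.0% of the amount charged, then wait 3.0 min
- eta: at 6.0 min take out 90% of the complex with one exchanged then present, then wait 3.0 min
- complex with one exchanged taken out counts as made
- the numbers in the tables scatter by 1 percentage point (one standard deviation)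
- what may be going on: starting complex + incoming ligand <-> leaving ligand + complex with one exchanged; incoming ligand -> decomposed reagent; complex with one exchanged -> over-reaction product; complex with one exchanged + incoming ligand <-> leaving ligand + complex with two exchanged
- additions bring no volume worth counting

Let S be starting complex and P complex with one exchanged, both in percent of charge. The dawn ledger at 6.00 min reads:

S: 42.4%
P: 30.2%
G, the gap, held by complex with two exchanged and over-reaction product: 27.4%

The entry to watch is G. Between 2.50 min and 6.00 min, S + P falls by 15 percentage points, while P averages 32.8%. That gives the leak constant λ, the fraction of P passing into G per minute: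

λ = 0.131 min⁻¹

This is a reading, with 1 point of scatter on each of its four numbers. Its half-life, ln(2)/λ, is 5.29 min, against a wait of 3.0 min.

The last two dawn readings average 32.4%, so I expect about that at 6.0 min. Over the wait, λ·P·3.0 min comes to 13 points at stake, and taking out 90% of P shelters 11 points of it. Shelter only keeps what is already made, so a gain over P at 6.0 min has to be new P. The dawn S readings at 5.00 min and 6.00 min, 41.2% and 42.4%, differ within the scatter, so I read the first step as near its balance, and taking out P, a product of that step, should let it run forward again. Alpha and beta push that step forward too, but their P stays under the leak. I reckon neither of them, so choosing eta is my judgement and not a sum.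

The forecast gives 32% and eta, with 33% after beta and 40% after eta. Its ground: “Removal wins because it stops both reverse reaction and over-reaction”.

    starting complex + incoming ligand ⇌ leaving ligand + complex with one exchanged (K = 3.38, k = 0.301 M⁻¹ s⁻¹)
    incoming ligand → decomposed reagent (k = 8.18 × 10⁻⁴ s⁻¹)
    complex with one exchanged → over-reaction product (k = 0.00212 s⁻¹)
    complex with one exchanged + incoming ligand ⇌ leaving ligand + complex with two exchanged (K = 0.324, k = 0.285 M⁻¹ s⁻¹)

The flask holds 31.0% at 6.0 min; eta is best, gaining 9.5 points and reaching 40.6%, while beta reaches 33.8%. At 6.00 min P is made at 0.395 of the rate at which it is used up. So, with λ as the use, doing nothing should lose λ·P·(1 − 0.395)·3.0 min = 7.4 points, and gamma loses 6.7 points. The neighbour charged with 5.0 mM holds 37.4% of P at 6.00 min; λ·P·6.0 min gives 29 points for it, and it holds 27.6% over-reaction product.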